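**Retrosynthetic overview**
1. Target 15 ⇐ C9 acetate and C8 senecioate put on last ⇐ 12, whose 1,10-epoxide is delivered from the free C8–OH onto the Z ring olefin of macrocycle 11.
2. Ten-membered ring: 11 ⇐ diene 10 by ring-closing metathesis (C1=C10).
3. Key bond C8–C9: 10 ⇐ aldehyde 9 + methacrolein. The enal carbonyl carbon is made nucleophilic (γ-siloxyallylchromium, an α-oxyallyl anion) and attacks the aldehyde carbon, a carbonyl-to-carbonyl, pinacol-type union that gives C8–OH and C9–OSiEt3 already differentiated.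
4. 9 ⇐ Z-enal 5 by allylboration (C3), OH-directed epoxidation (4,5-epoxide) and angeloylation; 5 ⇐ (S)-carvone by C3–C8 ring scission (carvone supplies C3–C8, the C7 stereocenter and the Z C4=C5 olefin).
5. Ring order: 4,5-epoxide (step 5), then the ten-membered carbocycle (step 9), then the 1,10-epoxide (step 10).

Assumption: the target is the enantiomer drawn, (1R,3S,4S,5S,7R,8S,9S,10R) in germacrane numbering (C7 isopropenyl, C8 senecioate, C9 acetate, C3 angelate, epoxides C1–C10 and C4–C5); these locants are used for all intermediates, and CIP letters in names are those of each compound itself.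

**Route**

Step 1
Reactants: 1 (S)-(+)-carvone
Product: 2 (5R,6RS)-6-acetoxy-2-methyl-5-(prop-1-en-2-yl)cyclohex-2-en-1-one (6-acetoxycarvone; C6 epimer mixture)
Conditions: Mn(OAc)3·2H2O (2.5 equiv), benzene, reflux, Dean–Stark
Reagents that add atoms: manganese triacetate dihydrate, CC(=O)[O-].CC(=O)[O-].CC(=O)[O-].[Mn+3].O.O
Why: Trivalent-manganese α′-acetoxylation of an enone (manganese enolate, α′-radical, acetate transfer) functionalises only the α′-methylene; the new centre is an epimer mixture that is erased in step 3, and the isopropenyl-bearing centre is untouched.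

Step 2
Reactants: 2 6-acetoxycarvone
Product: 3 (6R)-3-methyl-6-(prop-1-en-2-yl)cyclohex-3-ene-1,2-diol (mixture at C1 and C2)
Conditions: i-Bu2AlH (4 equiv), CH2Cl2, −78 → 0 °C; Rochelle salt
Reagents that add atoms: none
Why: Aluminium hydride 1,2-reduction of the enone carbonyl and reductive removal of the acetate give the vicinal diol; the diastereomer mixture does not matter because both carbinol carbons become aldehydes.

Step 3
Reactants: 3 diol
Product: 5 (2Z,5R)-6,6-dimethoxy-2-methyl-5-(prop-1-en-2-yl)hex-2-enal, via dialdehyde 4 (not isolated)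
Conditions: NaIO4, THF–H2O (pH 7), 0 °C; crude, then HC(OMe)3, CeCl3·7H2O (10 mol %), MeOH, 0 °C
Reagents that add atoms: trimethyl orthoformate, COC(OC)OC; methanol, CO
Why: Malaprade periodate glycol cleavage opens the ring so the Z geometry of C4=C5 is inherited from the cyclohexene, and Gemal–Luche acetalisation protects only the saturated C8 aldehyde because conjugated aldehydes are not acetalised under CeCl3 catalysis; C7 comes unchanged from carvone.

Step 4
Reactants: 5 Z-enal acetal
Product: 6 (4S,5Z,8R)-9,9-dimethoxy-5-methyl-8-(prop-1-en-2-yl)nona-1,5-dien-4-ol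
Conditions: (−)-Ipc2B(allyl), Et2O, −78 °C; then NaOH, H2O2, 0 °C → rt
Reagents that add atoms: (−)-B-allyldiisopinocampheylborane, C=CCB([C@@H]1C[C@@H]2C[C@H]([C@H]1C)C2(C)C)[C@@H]1C[C@@H]2C[C@H]([C@H]1C)C2(C)C
Why: Brown asymmetric allylboration through a chair Zimmerman–Traxler transition state; the borane derived from (+)-α-pinene adds allyl to the si face of the enal (reagent control), giving the 3S alcohol by 1,2-addition.

Step 5
Reactants: 6 homoallylic alcohol
Product: 7 (1S)-1-{(2R,3S)-3-[(2R)-3,3-dimethoxy-2-(prop-1-en-2-yl)propyl]-2-methyloxiran-2-yl}but-3-en-1-ol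
Conditions: mCPBA (1.05 equiv), NaHCO3, CH2Cl2, −20 → 0 °C
Reagents that add atoms: 3-chloroperbenzoic acid, OOC(=O)c1cccc(Cl)c1
Why: Henbest hydroxyl-directed peracid epoxidation; allylic 1,3-strain between C2 and the cis C6 substituent holds H3 in the olefin plane, so the hydrogen-bonded peracid is delivered to the OH face and the threo 4,5-epoxide forms, the OH-activated trisubstituted olefin reacting ahead of the isopropenyl and vinyl groups.

Step 6
Reactants: 7 epoxy alcohol
Product: 8 (1S)-1-{(2S,3S)-3-[(2R)-3,3-dimethoxy-2-(prop-1-en-2-yl)propyl]-2-methyloxiran-2-yl}but-3-en-1-yl (2Z)-2-methylbut-2-enoate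
Conditions: angelic acid, 2,4,6-trichlorobenzoyl chloride, Et3N, toluene, rt; then 7, 80 °C (no DMAP)
Reagents that add atoms: angelic acid, C/C=C(/C)C(=O)O
Why: Yamaguchi-type mixed-anhydride esterification run without DMAP acylates the hindered epoxy carbinol with retention (O-acylation) and does not isomerise the Z (angelate) double bond to tiglate.

Step 7
Reactants: 8 angelate acetal
Product: 9 (1S)-1-{(2S,3S)-3-[(2R)-2-formyl-3-methylbut-3-en-1-yl]-2-methyloxiran-2-yl}but-3-en-1-yl (2Z)-2-methylbut-2-enoate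
Conditions: PPTS (0.2 equiv), acetone–H2O (10:1), rt → 40 °C
Reagents that add atoms: water, O
Why: Mild acid-catalysed acetal hydrolysis frees the C8 aldehyde; the epoxide (deactivated by the neighbouring acyloxy group), the angelate and the α-stereocentre survive these weakly acidic conditions.

Step 8
Reactants: 9 aldehyde
Product: 10 (1S)-1-{(2S,3S)-3-[(2R,3S,4R)-3-hydroxy-5-methyl-2-(prop-1-en-2-yl)-4-(triethylsilyloxy)hex-5-en-1-yl]-2-methyloxiran-2-yl}but-3-en-1-yl (2Z)-2-methylbut-2-enoate
Conditions: CrCl2 (6 equiv), Et3SiCl (2.2 equiv), methacrolein (2.5 equiv), THF, 0 °C → rt, slow addition of 9 and methacrolein; pH 7 buffer work-up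
Reagents that add atoms: methacrolein, C=C(C)C=O; chlorotriethylsilane, CC[Si](Cl)(CC)CC
Why: Takai–Utimoto pinacol-type cross-coupling: divalent chromium and Et3SiCl reduce methacrolein to a γ-siloxyallylchromium reagent whose former carbonyl carbon (an umpoled α-oxyallyl anion) attacks the aldehyde carbon C8 through a chair transition state; the (E)-enol ether (OSiEt3 cis to the small methyl) gives the anti C8–OH/C9–OSi pair, Felkin–Anh attack anti to the isopropenyl group sets C8 relative to C7, and the two oxygens emerge differentiated.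

Step 9
Reactants: 10 diene
Product: 11 (1(10)Z,3S,4S,5S,7R,8S,9R)-3-angeloyloxy-4,5-epoxy-9-(triethylsilyloxy)germacra-1(10),11-dien-8-ol
Conditions: RuCl2(=CH-C6H4-2-O-i-Pr)(H2IMes) (second-generation Hoveyda–Grubbs catalyst, 15 mol %), 1,4-benzoquinone (cat.), toluene (1 mM), 80 °C, Ar sparge
Reagents that add atoms: none
Why: Ring-closing olefin metathesis between the vinyl group and the 1,1-disubstituted olefin with loss of ethylene; in a ten-membered ring the Z (ring-cis) trisubstituted olefin is expected because the E ruthenacycle is more strained, and the cis-epoxide turn helps bring the termini together.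

Step 10
Reactants: 11 macrocyclic homoallylic alcohol
Product: 12 (1R,3S,4S,5S,7R,8S,9S,10R)-3-angeloyloxy-1,10:4,5-diepoxy-9-(triethylsilyloxy)germacr-11-en-8-ol
Conditions: VO(acac)2 (5 mol %), t-BuOOH (1.5 equiv), 2,6-lutidine (0.3 equiv), CH2Cl2, 0 °C → rt
Reagents that add atoms: tert-butyl hydroperoxide, CC(C)(C)OO
Why: Vanadium-catalysed hydroxyl-directed epoxidation of a homoallylic alcohol (Mihelich model); allylic 1,3-strain holds H9 in the olefin plane so that C8 with its vanadate and the bulky OSiEt3 group lie on opposite faces, oxygen is delivered on the C8 face (1R,10R, erythro to C9–O), and the electron-rich trisubstituted olefin reacts ahead of the isopropenyl group.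

Step 11
Reactants: 12 diepoxy alcohol
Product: 13 (1R,3S,4S,5S,7R,8S,9S,10R)-3-angeloyloxy-1,10:4,5-diepoxy-8-senecioyloxy-9-(triethylsilyloxy)germacr-11-ene
Conditions: 3-methylbut-2-enoic acid, 2,4,6-trichlorobenzoyl chloride, Et3N, toluene, rt; then 12, DMAP, 40 °C
Reagents that add atoms: 3-methylbut-2-enoic acid, CC(C)=CC(=O)O
Why: Yamaguchi esterification of the hindered C8 alcohol; the pre-formed mixed anhydride avoids the vinylketene pathway that deconjugates senecioyl chloride, and the carbinol configuration is untouched.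

Step 12
Reactants: 13 silyl ether
Product: 15 (1R,3S,4S,5S,7R,8S,9S,10R)-9-acetoxy-3-angeloyloxy-1,10:4,5-diepoxy-8-senecioyloxygermacr-11-ene (CNP0276917.1), via alcohol 14 (not isolated)
Conditions: HF·pyridine, pyridine, THF, 0 °C; then Ac2O, DMAP, 0 °C → rt
Reagents that add atoms: acetic anhydride, CC(=O)OC(C)=O
Why: Buffered HF·pyridine cleaves the Si–O bond without epoxide opening or acyl migration, and the freed C9 hydroxyl is acetylated in the same flask (DMAP-catalysed acyl transfer) with retention.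

**Compound list**

1 | (S)-(+)-carvone | C=C(C)[C@H]1CC=C(C)C(=O)C1 | starting material
2 | 6-acetoxycarvone, (5R,6RS) | C=C(C)[C@H]1CC=C(C)C(=O)C1OC(C)=O | intermediate
3 | (6R)-3-methyl-6-(prop-1-en-2-yl)cyclohex-3-ene-1,2-diol, carbinol mixture | C=C(C)[C@H]1CC=C(C)C(O)C1O | intermediate
4 | (2Z,5R)-2-methyl-5-(prop-1-en-2-yl)hex-2-enedial | C=C(C)[C@H](C=O)C/C=C(/C)C=O | intermediate (not isolated)
5 | (2Z,5R)-6,6-dimethoxy-2-methyl-5-(prop-1-en-2-yl)hex-2-enal | C=C(C)[C@H](C(OC)OC)C/C=C(/C)C=O | intermediate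
6 | (4S,5Z,8R)-9,9-dimethoxy-5-methyl-8-(prop-1-en-2-yl)nona-1,5-dien-4-ol | C=C(C)[C@H](C(OC)OC)C/C=C(/C)[C@@H](O)CC=C | intermediate
7 | threo 4,5-epoxy alcohol (name in step 5) | C=C(C)[C@H](C(OC)OC)C[C@@H]1O[C@]1(C)[C@@H](O)CC=C | intermediate
8 | C3 angelate of 7 (name in step 6) | C=C(C)[C@H](C(OC)OC)C[C@@H]1O[C@]1(C)[C@@H](OC(=O)/C(C)=C\C)CC=C | intermediate
9 | C8 aldehyde (name in step 7) | C=C(C)[C@H](C=O)C[C@@H]1O[C@]1(C)[C@@H](OC(=O)/C(C)=C\C)CC=C | intermediate
10 | anti C8-hydroxy, C9-triethylsilyloxy diene (name in step 8) | C=C(C)[C@H]([C@H](O)[C@H](O[Si](CC)(CC)CC)C(C)=C)C[C@@H]1O[C@]1(C)[C@@H](OC(=O)/C(C)=C\C)CC=C | intermediate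
11 | (1(10)Z)-3-angeloyloxy-4,5-epoxy-9-(triethylsilyloxy)germacra-1(10),11-dien-8-ol | C=C(C)[C@H]1C[C@@H]2O[C@]2(C)[C@@H](OC(=O)/C(C)=C\C)C/C=C(C)\[C@@H](O[Si](CC)(CC)CC)[C@H]1O | intermediate
12 | 3-angeloyloxy-1,10:4,5-diepoxy-9-(triethylsilyloxy)germacr-11-en-8-ol | C=C(C)[C@H]1C[C@@H]2O[C@]2(C)[C@@H](OC(=O)/C(C)=C\C)C[C@H]2O[C@@]2(C)[C@@H](O[Si](CC)(CC)CC)[C@H]1O | intermediate
13 | 8-senecioate of 12 | C=C(C)[C@H]1C[C@@H]2O[C@]2(C)[C@@H](OC(=O)/C(C)=C\C)C[C@H]2O[C@@]2(C)[C@@H](O[Si](CC)(CC)CC)[C@H]1OC(=O)C=C(C)C | intermediate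
14 | (1R,3S,4S,5S,7R,8S,9S,10S)-3-angeloyloxy-1,10:4,5-diepoxy-8-senecioyloxygermacr-11-en-9-ol | C=C(C)[C@H]1C[C@@H]2O[C@]2(C)[C@@H](OC(=O)/C(C)=C\C)C[C@H]2O[C@@]2(C)[C@@H](O)[C@H]1OC(=O)C=C(C)C | intermediate (not isolated)
15 | CNP0276917.1 | C=C(C)[C@H]1C[C@@H]2O[C@]2(C)[C@@H](OC(=O)/C(C)=C\C)C[C@H]2O[C@@]2(C)[C@@H](OC(C)=O)[C@H]1OC(=O)C=C(C)C | target

**Step count and risks**

Total steps: 12, all in one linear sequence from (S)-carvone; every other input is a commercial reagent. Longest linear sequence: 12.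

The three steps most likely to fail:

Step 8 (chromium pinacol-type coupling). The anti/syn ratio depends on the E/Z preference of the 2-methyl-substituted siloxyallylchromium. Felkin control at C8 is only moderate, since isopropenyl and CH2R are similar in size. The trivalent chromium alkoxide at O8 may also be silylated, or may open the 4,5-epoxide. Fallback, setting out from 9 and returning at 10: run the L-proline-catalysed aldol of 9 with hydroxyacetone (catalyst-controlled, anti) to give the 8,9-dihydroxy methyl ketone F1. Triethylsilylate the less hindered α-ketol hydroxyl at C9 (Et3SiCl, imidazole, −40 °C) to give the 9-O-triethylsilyl ether F2. Methylenate the ketone with Cp2Ti(μ-Cl)(μ-CH2)AlMe2 (Tebbe reagent, THF, −40 °C) to reach 10.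

Step 9 (ring-closing metathesis). Forming a trisubstituted olefin in a ten-membered carbocycle is slow, closure onto the isopropenyl group (eight-membered ring) competes, and the Z geometry is a ring-strain argument, not a certainty. Fallback, setting out from 8 and returning at 11: close the ring at C8–C9 instead. Cross-metathesis of 8 with methacrolein (same ruthenium catalyst, CH2Cl2, 40 °C) gives the (E)-enal acetal F3. PPTS hydrolysis gives the dialdehyde F4. Slow addition of F4 to CrCl2/Et3SiCl in THF at high dilution reduces the enal to the siloxyallylchromium, which attacks the C8 aldehyde intramolecularly; the ring olefin is re-formed inside the closing ten-membered ring, giving 11.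

Step 10 (vanadium-directed epoxidation). The C8 hydroxyl is also homoallylic to the isopropenyl group. The free C8–OH sits γ,δ to the 4,5-epoxide and may open it transannularly under Lewis-acidic pentavalent vanadium. Fallback, setting out from 11 and returning at 14: acylate first, so that no free C8–OH remains, to give the 8-O-senecioate F5 (conditions of step 11). Remove the silyl group (HF·pyridine) to give the C9 allylic alcohol F6. Oxidise with MnO2 to the Z-enone F7. Epoxidise the enone nucleophilically (t-BuOOH, DBU, CH2Cl2), which does not touch the isopropenyl group, to give the cis-1,10-epoxy-9-ketone F8. Reduce with Zn(BH4)2 (Et2O, −20 °C; chelation control gives the erythro epoxy alcohol) to 14, and finish with the acetylation of step 12.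

**Further compounds**

F1 | step 8 | anti-8,9-dihydroxy methyl ketone (analogue of 10 with C9–OH and C10 as acetyl carbon) | C=C(C)[C@H]([C@H](O)[C@H](O)C(C)=O)C[C@@H]1O[C@]1(C)[C@@H](OC(=O)/C(C)=C\C)CC=C
F2 | step 8 | 9-O-triethylsilyl ether of F1 | C=C(C)[C@H]([C@H](O)[C@H](O[Si](CC)(CC)CC)C(C)=O)C[C@@H]1O[C@]1(C)[C@@H](OC(=O)/C(C)=C\C)CC=C
F3 | step 9 | (E)-enal dimethyl acetal (8 with the vinyl group extended to an (E)-2-methylpropenal unit) | C=C(C)[C@H](C(OC)OC)C[C@@H]1O[C@]1(C)[C@@H](OC(=O)/C(C)=C\C)C/C=C(\C)C=O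
F4 | step 9 | dialdehyde (C8 aldehyde and C9 (E)-enal) | C=C(C)[C@H](C=O)C[C@@H]1O[C@]1(C)[C@@H](OC(=O)/C(C)=C\C)C/C=C(\C)C=O
F5 | step 10 | 8-O-senecioate of 11 | C=C(C)[C@H]1C[C@@H]2O[C@]2(C)[C@@H](OC(=O)/C(C)=C\C)C/C=C(C)\[C@@H](O[Si](CC)(CC)CC)[C@H]1OC(=O)C=C(C)C
F6 | step 10 | C9 allylic alcohol from F5 | C=C(C)[C@H]1C[C@@H]2O[C@]2(C)[C@@H](OC(=O)/C(C)=C\C)C/C=C(C)\[C@@H](O)[C@H]1OC(=O)C=C(C)C
F7 | step 10 | (1(10)Z)-9-ketone (Z-enone) | C=C(C)[C@H]1C[C@@H]2O[C@]2(C)[C@@H](OC(=O)/C(C)=C\C)C/C=C(C)\C(=O)[C@H]1OC(=O)C=C(C)C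
F8 | step 10 | cis-1,10-epoxy-9-ketone | C=C(C)[C@H]1C[C@@H]2O[C@]2(C)[C@@H](OC(=O)/C(C)=C\C)C[C@H]2O[C@@]2(C)C(=O)[C@H]1OC(=O)C=C(C)C
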